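The closed, stirred vessel stood at 20 °C with Sunday's charge, and at 10 min I had to say what it held and which move was worth making.

| setting | Sunday's | flask |
|---|---|---|
| starting material | 1 mM | 1.0 mM |
| second substrate | 0.70 equiv | 0.700 equiv |
| free enzyme | 0.01 mol% | 0.01 mol% |
| temperature | 20 °C | 20 °C |
| remark | the very flask that is asked about, followed so far |  |
| time |  | 10 min |

Sunday's run (percent of the starting material charged)

| time / min | target / % |
|---|---|
| 0.833 | 26.6 |
| 2.50 | 45.2 |
| 5.00 | 51.8 |
| 8.00 | 53.9 |
| 10.0 | 53.5 |

(scatter of a reading: 0.3 percentage points)

- west: at 10 min add free enzyme, 100 % of the amount charged, then wait 5.0 min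
- south: change nothing and wait 5.0 min more
- south-west: at 10 min add second substrate, 100 % of the amount charged, then wait 5.0 min
- north-west: at 10 min raise the temperature by 25 K, then wait 5.0 min
- east: at 10 min take out 90 % of the target then present, then wait 5.0 min

- target taken out counts as made
- the earlier runs do not show what temperature does; that part of a forecast is a guess
- additions bring no volume worth counting

1. target, in percent of the starting material first charged, at 10 min
2. what to do for the largest gain in target; "none" if nothing gains more than 2 percentage points (west / south / south-west / north-west / east / none)
3. target present, with what was taken out counted in, in percent of the starting material first charged, after south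
4. target present, with what was taken out counted in, in percent of the starting material first charged, after south-west

I began with the last two readings, 53.9 % and 53.5 %, which lie close together, so I took their mean, 53.7 %, as the target at 10 min. Second substrate is the limiting reagent here, and 23.3 % of its charge stood unused. My bet was that the enzyme wears out at a steady rate while its turnover follows the second substrate present. Then, with starting material and enzyme charges held, one charge of enzyme lowers the logarithm of the second substrate by a fixed amount, whatever amount of second substrate was charged. I called this the reach of the charge, the natural logarithm of second substrate charged over second substrate left at the end, here 1.46.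

The weak link was the steady wearing, so I tested it. If it holds, the distance still to go in that logarithm must shrink at a constant rate. The distance was 0.979 at 0.833 min, 0.420 at 2.50 min and 0.110 at 5.00 min. The two intervals give 0.508 min⁻¹ and 0.536 min⁻¹, so the link held, although the readings do not prove it. Overall I read a rate of 0.524 min⁻¹, a half-life of 1.32 min, which by this reckoning leaves 0.529 % of the catalyst working at 10 min.

Each move followed from this. That working remnant has 0.529 % of the reach left to use, so I reckoned south at a gain of 0.13 percentage points, and south-west, with more second substrate under the same remnant, at 0.67 points. I took a fresh charge of enzyme to have the full reach again, which in my reckoning leaves 5.42 % of the first charge of second substrate and gains 13 points. Taking target out leaves the second substrate as it stands, so I put east with south, and warming stayed a guess. I committed to west.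

The forecast gave 53.7 % now, 53.7 % after south and 80 % after south-west, and chose south-west, holding that “the flask is at equilibrium”, where my reckoning parted from it. The flask gave 53.9 %, then 54.1 % after south and 54.6 % after south-west, and the best move was west, with a gain of 12 points.

    free enzyme → unfolded enzyme (k = 7.03 × 10⁻⁴ s⁻¹, Ea = 240 kJ mol⁻¹)
    starting material + free enzyme ⇌ starting complex (K = 5000 M⁻¹, k = 1.65 × 10⁶ M⁻¹ s⁻¹, Ea = 14.0 kJ mol⁻¹, ΔH = −60.0 kJ mol⁻¹)
    second substrate + starting complex ⇌ ternary complex (K = 890 M⁻¹, k = 6.45 × 10⁷ M⁻¹ s⁻¹, Ea = 11.0 kJ mol⁻¹, ΔH = −26.0 kJ mol⁻¹)
    ternary complex → free enzyme + target (k = 230 s⁻¹, Ea = 52.0 kJ mol⁻¹)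
    starting complex → spent catalyst (k = 0.0135 s⁻¹, Ea = 77.0 kJ mol⁻¹)
    (constants at 20 °C)

In this flask 97.4 % of the catalyst was spent catalyst at 10.0 min, far more than the 1.93 % unfolded enzyme, while 23 % of the second substrate stood unused, and a second reach of 1.46 on that remainder, reckoned at 13 points, came out at 12 points under west. The neighbour flask charged with 0.420 equiv of second substrate and the same starting material and enzyme should, by the same reach, keep 23.2 % of its charge and make 32.2 %, and it kept 23 % and made 32.5 %.

All runs come from a simulation for an exercise, noise included.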